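**Plan**

- Retrosynthesis: the MOM ethers are removed and the C4 carbonyl of unit 1 (the 7-methoxyflavanone) is taken back to CH2. Ring C of that flavan is then cut at O1–C2 and C3–C4. The diaryl ether is cut between its oxygen and C3' of ring B of unit 1.
- Enabling feature: ring C of unit 1 is a dihydropyran fused to the phloroglucinol-type ring A. O1–C8a–C4a–C4 is therefore the oxa-diene of an ortho-quinone methide pushed by the 5- and 7-oxygens, and C2–C3 is the vinyl group of a para-oxygenated ring B styrene.
- Forward: a ring A salicyl alcohol (3 steps) and a vinylarylboronic acid (3 steps) are made separately. The boronic acid is joined to O-4' of 7-O-MOM-(2S)-naringenin by Chan–Lam coupling, so all rings of unit 2 are bought.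
- Ring C of unit 1 is the only ring built, by hetero-[4+2]. C4–H oxidation (DDQ/water, then Dess–Martin) and acid deprotection finish the route.
- Stereochemistry: C2 of unit 2 comes from (2S)-naringenin and never meets strong base, because the Wittig reaction is run before the coupling. C2 of unit 1 is set in the cycloaddition by the chiral phosphoric acid.

Key step: step 9

Assumption: purchased (2S)-naringenin is taken as enantiomerically pure; its ee is checked and, if needed, raised on a chiral phase before step 7.
Assumption: the route is written for the enantiomer of the acid that delivers the (2S) product; the sense of induction cannot be derived from analogy, and a calibration run showing which C2 epimer forms settles the choice.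

Step 1
Reactants: 1 2,4,6-trihydroxybenzaldehyde
Product: 2 2,6-dihydroxy-4-methoxybenzaldehyde
Conditions: Me2SO4 (1.0 equiv), K2CO3 (1.0 equiv), acetone, rt
Reagents that add atoms: dimethyl sulfate, COS(=O)(=O)OC
Why: Williamson-type O-methylation; the 4-OH is para to the formyl group and is the only hydroxyl not held in a hydrogen bond to it, so one equivalent of a hard electrophile under weak base should alkylate there first.

Step 2
Reactants: 2 2,6-dihydroxy-4-methoxybenzaldehyde
Product: 3 2-hydroxy-4-methoxy-6-(methoxymethoxy)benzaldehyde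
Conditions: MOMCl (1.05 equiv), i-Pr2NEt (1.2 equiv), CH2Cl2, 0 °C
Reagents that add atoms: chloromethyl methyl ether, COCCl
Why: MOM protection of one of two equivalent hydroxyls; after the first alkylation the remaining OH is locked in the hydrogen bond to the aldehyde and reacts much more slowly, which secures mono-protection.

Step 3
Reactants: 3 2-hydroxy-4-methoxy-6-(methoxymethoxy)benzaldehyde
Product: 4 2-(hydroxymethyl)-5-methoxy-3-(methoxymethoxy)phenol
Conditions: NaBH4, THF–EtOH, −10 °C, short time; pH 7 phosphate buffer; run directly before step 9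
Reagents that add atoms: none
Why: Borohydride 1,2-reduction of an aromatic aldehyde; low temperature and a neutral quench are chosen because this electron-rich salicyl alcohol loses water easily, and 4 is used without storage.

Step 4
Reactants: 5 3-bromo-4-hydroxybenzaldehyde
Product: 6 3-bromo-4-(methoxymethoxy)benzaldehyde
Conditions: MOMCl (1.2 equiv), i-Pr2NEt (1.5 equiv), CH2Cl2, 0 °C to rt
Reagents that add atoms: chloromethyl methyl ether, COCCl
Why: MOM protection of an acidic phenol (para formyl, ortho bromine); the acetal oxygen later stabilises the ortho-lithio species by chelation.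

Step 5
Reactants: 6 3-bromo-4-(methoxymethoxy)benzaldehyde
Product: 7 2-bromo-1-(methoxymethoxy)-4-vinylbenzene
Conditions: Ph3PCH3Br, KOt-Bu, THF, 0 °C to rt
Reagents that add atoms: methyltriphenylphosphonium bromide, C[P+](c1ccccc1)(c1ccccc1)c1ccccc1.[Br-]
Why: Wittig methylenation of an aromatic aldehyde, placed here so that the basic ylide never meets the base-sensitive flavanone of unit 2.

Step 6
Reactants: 7 2-bromo-1-(methoxymethoxy)-4-vinylbenzene
Product: 10 [2-(methoxymethoxy)-5-vinylphenyl]boronic acid, via aryllithium 8 (not isolated), via lithium aryltriisopropoxyborate 9 (not isolated)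
Conditions: n-BuLi added to 7 + B(Oi-Pr)3, THF–toluene, −78 °C (in situ quench); then 1 M HCl to pH 5, 0 °C
Reagents that add atoms: triisopropyl borate, CC(C)OB(OC(C)C)OC(C)C; water, O
Why: Bromine–lithium exchange with in situ borate trapping and mild hydrolysis; at −78 °C exchange outruns butyllithium addition to the styrene, the MOM oxygen chelates lithium, and the borate already present keeps the lifetime of 8 short.

Step 7
Reactants: 11 (2S)-naringenin
Product: 12 (2S)-5-hydroxy-2-(4-hydroxyphenyl)-7-(methoxymethoxy)chroman-4-one (7-O-MOM-naringenin)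
Conditions: MOMCl (1.0 equiv), i-Pr2NEt (1.1 equiv), THF, 0 °C
Reagents that add atoms: chloromethyl methyl ether, COCCl
Why: Regioselective O-alkylation; the 7-OH (para to the carbonyl) is the most acidic and the 5-OH is chelated, so one equivalent of base and MOMCl should leave the 4'-OH free, and the 7-phenoxide disfavours retro-oxa-Michael opening so C2 is untouched.

Step 8
Reactants: 12 7-O-MOM-naringenin; 10 [2-(methoxymethoxy)-5-vinylphenyl]boronic acid
Product: 13 (2S)-5-hydroxy-7-(methoxymethoxy)-2-{4-[2-(methoxymethoxy)-5-vinylphenoxy]phenyl}chroman-4-one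
Conditions: 10 (2 equiv), Cu(OAc)2 (2 equiv), pyridine (5 equiv), 4 Å MS, CH2Cl2, dry air, rt
Reagents that add atoms: none
Why: Chan–Lam oxidative C–O coupling at room temperature with pyridine as the only base; the free 4'-OH is arylated while the chelated, electron-poor 5-OH is a poor partner, and the absence of strong base or heat keeps the flavanone ring closed and C2 intact.

Step 9
Reactants: 4 2-(hydroxymethyl)-5-methoxy-3-(methoxymethoxy)phenol; 13 unit 2 flavanone bearing the ring B styrene
Product: 15 (2S)-5-hydroxy-2-[4-(5-{(2S)-7-methoxy-5-(methoxymethoxy)chroman-2-yl}-2-(methoxymethoxy)phenoxy)phenyl]-7-(methoxymethoxy)chroman-4-one, via ortho-quinone methide 14 (not isolated)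
Conditions: TRIP [3,3'-bis(2,4,6-triisopropylphenyl)-1,1'-binaphthyl-2,2'-diyl hydrogen phosphate] (10 mol %, enantiomer giving the (2S) flavan), 4 Å MS, toluene, 0 °C; 4 (2.5 equiv) added by syringe pump over 12 h
Reagents that add atoms: none
Why: Proposed new method: the phosphoric acid protonates the benzylic hydroxyl of 4, whose departure is pushed by the para methoxy group and the two ortho oxygens, and methide 14 stays hydrogen-bonded to the phosphate through its carbonyl oxygen; its oxa-diene O=C–C=CH2 then takes up the vinyl group of 13 in an inverse-electron-demand hetero-Diels–Alder reaction that is concerted but strongly asynchronous, C3–C4 forming first and O1–C2 closing as charge builds on the benzylic carbon para to the MOM-oxy group. The closest known reactions are the thermal or acid-promoted [4+2] of ortho-quinone methides with styrenes to racemic flavans and the chiral-phosphoric-acid-catalysed oxa-[4+2] of aryl-substituted methides with hydroxystyrenes, vinylindoles or enamides; new here are the unsubstituted methide carbon and a styrene without a hydrogen-bond donor. Ring C (O1–C2–C3–C4–C4a–C8a) closes by intermolecular [4+2] cycloaddition, driven by rearomatisation of ring A. C2, the only new stereocentre, is made at the oxygen terminus of the diene, directly beside the bound phosphate, so the 2,4,6-triisopropylphenyl walls must select both the styrene face and the endo or exo placement of ring B, while the distant C2 of unit 2 exerts no bias and is untouched by the weak acid. Regiochemistry (aryl on C2) follows from pairing the nucleophilic styrene CH2 with the electrophilic methide CH2. The chemoselectivity needed is cycloaddition ahead of methide self-condensation and Friedel–Crafts attack on ring A of 15, which slow addition of an excess of cheap 4 to the electron-rich styrene is meant to secure, and the MOM ethers, ketone and chelated 5-OH tolerate the conditions.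

Step 10
Reactants: 15 flavan–flavanone
Product: 16 (2S)-5-hydroxy-2-[4-(5-{(2S)-4-hydroxy-7-methoxy-5-(methoxymethoxy)chroman-2-yl}-2-(methoxymethoxy)phenoxy)phenyl]-7-(methoxymethoxy)chroman-4-one (C4 carbinol epimers, used together)
Conditions: DDQ (1.2 equiv), CH2Cl2–pH 7 aqueous phosphate buffer (10:1), 0 °C to rt
Reagents that add atoms: water, O
Why: DDQ benzylic C–H oxidation by hydride abstraction, known for 5,7-dialkoxyflavans; the C4 cation is stabilised by O1 and the 5-oxygen (ortho) and the 7-OMe (para) and is captured by water, whereas C2–H of unit 1 sits on the less donor-rich ring B and unit 2 is deactivated by its carbonyl, so both C2 centres should stay intact, and the new C4 centre is erased in step 11.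

Step 11
Reactants: 16 flavan-4-ol–flavanone
Product: 17 (2S)-5-hydroxy-2-[4-(5-{(2S)-7-methoxy-5-(methoxymethoxy)-4-oxochroman-2-yl}-2-(methoxymethoxy)phenoxy)phenyl]-7-(methoxymethoxy)chroman-4-one
Conditions: Dess–Martin periodinane (1.3 equiv), NaHCO3, CH2Cl2, 0 °C to rt
Reagents that add atoms: none
Why: Dess–Martin oxidation of a secondary benzylic alcohol under buffered, non-basic conditions, which neither ionises the acid-labile carbinol nor opens either flavanone ring; both C4 epimers converge on one ketone.

Step 12
Reactants: 17 tris-MOM biflavanone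
Product: 18 7-O-methyltetrahydroochnaflavone, (2S) in both units
Conditions: HCl (1.25 M in MeOH), MeOH–THF, 40 °C
Reagents that add atoms: none
Why: Acid-catalysed acetal exchange with methanol (MOM cleavage); the aryl methyl ether, diaryl ether and ketones are inert, and acid at moderate temperature avoids the phenoxide-driven retro-oxa-Michael opening that would scramble C2 of either unit.

**Compound list**

1 | 2,4,6-trihydroxybenzaldehyde | O=Cc1c(O)cc(O)cc1O | starting material
2 | 2,6-dihydroxy-4-methoxybenzaldehyde | COc1cc(O)c(C=O)c(O)c1 | intermediate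
3 | 2-hydroxy-4-methoxy-6-(methoxymethoxy)benzaldehyde | COCOc1cc(OC)cc(O)c1C=O | intermediate
4 | 2-(hydroxymethyl)-5-methoxy-3-(methoxymethoxy)phenol | COc1cc(O)c(CO)c(OCOC)c1 | intermediate
5 | 3-bromo-4-hydroxybenzaldehyde | O=Cc1ccc(O)c(Br)c1 | starting material
6 | 3-bromo-4-(methoxymethoxy)benzaldehyde | COCOc1ccc(C=O)cc1Br | intermediate
7 | 2-bromo-1-(methoxymethoxy)-4-vinylbenzene | C=Cc1ccc(OCOC)c(Br)c1 | intermediate
8 | [2-(methoxymethoxy)-5-vinylphenyl]lithium (not isolated) | C=Cc1ccc(OCOC)c([Li])c1 | intermediate
9 | lithium [2-(methoxymethoxy)-5-vinylphenyl]triisopropoxyborate (not isolated) | [Li+].C=Cc1ccc(OCOC)c(c1)[B-](OC(C)C)(OC(C)C)OC(C)C | intermediate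
10 | [2-(methoxymethoxy)-5-vinylphenyl]boronic acid | C=Cc1ccc(OCOC)c(B(O)O)c1 | intermediate
11 | (2S)-naringenin | Oc1ccc([C@@H]2CC(=O)c3c(O)cc(O)cc3O2)cc1 | starting material
12 | (2S)-5-hydroxy-2-(4-hydroxyphenyl)-7-(methoxymethoxy)chroman-4-one | Oc1ccc([C@@H]2CC(=O)c3c(O)cc(OCOC)cc3O2)cc1 | intermediate
13 | (2S)-5-hydroxy-7-(methoxymethoxy)-2-{4-[2-(methoxymethoxy)-5-vinylphenoxy]phenyl}chroman-4-one | C=Cc1ccc(OCOC)c(Oc3ccc([C@@H]4CC(=O)c5c(O)cc(OCOC)cc5O4)cc3)c1 | intermediate
14 | 3-methoxy-5-(methoxymethoxy)-6-methylidenecyclohexa-2,4-dien-1-one (not isolated) | C=C1C(=O)C=C(OC)C=C1OCOC | intermediate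
15 | flavan–flavanone, (2S) in both units, C4 of unit 1 = CH2 | COc1cc(OCOC)c2c(c1)O[C@H](c1ccc(OCOC)c(Oc3ccc([C@@H]4CC(=O)c5c(O)cc(OCOC)cc5O4)cc3)c1)CC2 | intermediate
16 | flavan-4-ol–flavanone, (2S) in both units, C4 epimers | COc1cc(OCOC)c2c(c1)O[C@H](c1ccc(OCOC)c(Oc3ccc([C@@H]4CC(=O)c5c(O)cc(OCOC)cc5O4)cc3)c1)CC2O | intermediate
17 | tris-MOM biflavanone, (2S) in both units | COc1cc(OCOC)c2c(c1)O[C@H](c1ccc(OCOC)c(Oc3ccc([C@@H]4CC(=O)c5c(O)cc(OCOC)cc5O4)cc3)c1)CC2=O | intermediate
18 | 7-O-methyltetrahydroochnaflavone | COc1cc(O)c2c(c1)O[C@H](c1ccc(O)c(Oc3ccc([C@@H]4CC(=O)c5c(O)cc(O)cc5O4)cc3)c1)CC2=O | target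

**Step count**

Total steps: 12. Longest linear sequence: 8 (steps 4, 5, 6, 8, 9, 10, 11, 12).

**Steps most likely to fail**

1. Step 9. Facial selectivity may be poor, because the methide carbon carries no substituent and the styrene offers the catalyst no hydrogen bond. The methide may also be lost to self-condensation or to alkylation of electron-rich arenes.

   The fallback sets out from 4 and 7 and comes back at 15. It moves the cycloaddition ahead of the ether coupling and takes the C2 configuration from a resolution on a small fragment: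
   - Fresh 4 is added slowly to an excess of bromostyrene 7 with diphenyl phosphate, (PhO)2P(O)OH, in toluene. This is the known non-asymmetric methide–styrene [4+2] and gives racemic bromoflavan F1.
   - Preparative chromatography on a chiral phase gives (2S)-bromoflavan F2. The (2R)-bromoflavan F3 is set aside.
   - F2 contains no carbonyl group and tolerates n-BuLi/B(Oi-Pr)3 at −78 °C. This gives flavan aryllithium F4, then flavan lithium borate F5, and after mild acid flavan boronic acid F6.
   - Chan–Lam coupling of F6 with phenol 12 under the conditions of step 8 gives 15.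

2. Step 8. Transmetalation of the ortho-substituted boronic acid may be slow and lose out to protodeboronation. Copper may be tied up by the 5-OH/4-carbonyl chelate. Configuration may erode slowly through opening of the 4'-hydroxyflavanone.

   The fallback sets out from 12 and 10 and comes back at 13, with the polarity of the coupling reversed:
   - 12 is sulfonylated at O-4' (PhNTf2, i-Pr2NEt, CH2Cl2) to naringenin 4'-triflate F7.
   - Miyaura borylation (B2pin2, Pd(dppf)Cl2, KOAc, dioxane, 80 °C) gives pinacol boronate F8.
   - NaIO4/NH4OAc in aqueous acetone frees the unhindered flavanone boronic acid F9.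
   - In parallel, 10 is oxidised with H2O2 in THF–water to 2-(methoxymethoxy)-5-vinylphenol F10.
   - Chan–Lam coupling of F9 with F10 (Cu(OAc)2, pyridine, 4 Å MS, CH2Cl2, air) gives 13.

3. Step 10. Proton loss from C3 of the C4 cation (dehydrogenation) may outrun capture by water, or the carbinol may re-ionise during isolation.

   The fallback sets out from 15 and comes back at 16. It replaces direct hydroxylation by dehydrogenation followed by hydration:
   - DDQ in dry dioxane completes the known dehydrogenation of a 7-oxygenated flavan to flav-3-ene F11. F11 is kept from light so that the pyran does not open electrocyclically.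
   - Mukaiyama hydration (Mn(dpm)3 cat., PhSiH3, O2, i-PrOH, 0 °C, then P(OEt)3) delivers hydrogen to C3 and oxygen to the ring A benzylic radical at C4. This gives 16.

Further compounds
F1 | step 9 | rac-2-[3-bromo-4-(methoxymethoxy)phenyl]-7-methoxy-5-(methoxymethoxy)chromane | COc1cc(OCOC)c2c(c1)OC(c1ccc(OCOC)c(Br)c1)CC2
F2 | step 9 | (2S)-2-[3-bromo-4-(methoxymethoxy)phenyl]-7-methoxy-5-(methoxymethoxy)chromane | COc1cc(OCOC)c2c(c1)O[C@H](c1ccc(OCOC)c(Br)c1)CC2
F3 | step 9 | (2R)-2-[3-bromo-4-(methoxymethoxy)phenyl]-7-methoxy-5-(methoxymethoxy)chromane | COc1cc(OCOC)c2c(c1)O[C@@H](c1ccc(OCOC)c(Br)c1)CC2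
F4 | step 9 | {5-[(2S)-7-methoxy-5-(methoxymethoxy)chroman-2-yl]-2-(methoxymethoxy)phenyl}lithium | COc1cc(OCOC)c2c(c1)O[C@H](c1ccc(OCOC)c([Li])c1)CC2
F5 | step 9 | lithium {5-[(2S)-7-methoxy-5-(methoxymethoxy)chroman-2-yl]-2-(methoxymethoxy)phenyl}triisopropoxyborate | [Li+].COc1cc(OCOC)c2c(c1)O[C@H](c1ccc(OCOC)c(c1)[B-](OC(C)C)(OC(C)C)OC(C)C)CC2
F6 | step 9 | {5-[(2S)-7-methoxy-5-(methoxymethoxy)chroman-2-yl]-2-(methoxymethoxy)phenyl}boronic acid | COc1cc(OCOC)c2c(c1)O[C@H](c1ccc(OCOC)c(B(O)O)c1)CC2
F7 | step 8 | 4-[(2S)-5-hydroxy-7-(methoxymethoxy)-4-oxochroman-2-yl]phenyl trifluoromethanesulfonate | O=S(=O)(Oc1ccc([C@@H]2CC(=O)c3c(O)cc(OCOC)cc3O2)cc1)C(F)(F)F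
F8 | step 8 | (2S)-5-hydroxy-7-(methoxymethoxy)-2-[4-(4,4,5,5-tetramethyl-1,3,2-dioxaborolan-2-yl)phenyl]chroman-4-one | CC1(C)OB(OC1(C)C)c1ccc([C@@H]2CC(=O)c3c(O)cc(OCOC)cc3O2)cc1
F9 | step 8 | {4-[(2S)-5-hydroxy-7-(methoxymethoxy)-4-oxochroman-2-yl]phenyl}boronic acid | OB(O)c1ccc([C@@H]2CC(=O)c3c(O)cc(OCOC)cc3O2)cc1
F10 | step 8 | 2-(methoxymethoxy)-5-vinylphenol | C=Cc1ccc(OCOC)c(O)c1
F11 | step 10 | flav-3-ene–flavanone, (2S) in both units (C3=C4 in unit 1) | COc1cc(OCOC)c2c(c1)O[C@H](c1ccc(OCOC)c(Oc3ccc([C@@H]4CC(=O)c5c(O)cc(OCOC)cc5O4)cc3)c1)C=C2
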